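**Retrosynthetic overview**

- Target ⇐ O‑methylation, removal of a chiral 1‑arylethyl group from O4, C(Ar)=CH2 → C(Ar)=O, and C6 allylation ⇐ 6‑monosubstituted 4‑alkoxycyclohex‑2‑enone 13 (side‑chain ketone masked as a 1‑arylvinyl group).
- 13 ⇐ one‑pot [4+2] / –CO2 / [3,3] from 5‑(allylic‑oxy)‑2‑pyrone 8 and chiral enol ether 10. The cycloaddition forms the ring bonds C3–C4 and C5–C6 of the cyclohexenone; the Claisen shift then forms C6–C(side chain).
- Enabling feature: in the cyclohexenone ring the C4(OR)–C5H2 pair is an enol‑ether two‑carbon unit set between C3 and C6 of the four‑carbon unit C6–C1(=O)–C2=C3. That is a 2‑pyrone/vinyl ether adduct minus CO2 that has kept its alkoxy group. The C1 ketone with γ,δ‑unsaturated branches on C6 (C1(=O)–C6–CHMe–C(Ar)=CH2 and C1(=O)–C6–CH2–CH=CH2) is a Claisen retron, which is what diverts the pyrone adduct from aromatising.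
- 8 ⇐ Mitsunobu coupling of 5‑hydroxy‑2‑pyrone 4 (furfuryl alcohol, Achmatowicz, oxidation) with (E)‑allylic alcohol 7 (but‑2‑yn‑1‑ol + aryl Grignard reagent).
- Ring order: furan → pyranone → 2‑pyrone → bridged lactone → cyclohexadiene → cyclohexenone; the dimethoxyphenyl ring is bought.

Key step: step 6

Remark: the sense of induction by enol ether 10 is taken from the s‑trans, C–H‑eclipsed model of 1‑arylethyl enol ethers (aryl ring covering one π‑face); if it proved opposite, the equally available (1R)‑alcohol would be used with no other change.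

**Route**

Step 1
Reactants: 1 furan‑2‑ylmethanol (furfuryl alcohol)
Product: 2 6‑hydroxy‑2H‑pyran‑3(6H)‑one (racemic lactol)
Conditions: mCPBA, CH2Cl2, 0 °C
Reagents that add atoms: m‑chloroperbenzoic acid, O=C(OO)c1cccc(Cl)c1
Why: Achmatowicz oxidative ring expansion of a furfuryl alcohol should give the pyranone hemiacetal; its stereocentre is removed in step 2.

Step 2
Reactants: 2 6‑hydroxy‑2H‑pyran‑3(6H)‑one
Product: 4 5‑hydroxy‑2H‑pyran‑2‑one, via 2H‑pyran‑2,5(6H)‑dione 3 (not isolated)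
Conditions: CrO3, H2SO4, acetone, 0 °C; then Et3N (cat.), CH2Cl2, 0 °C
Reagents that add atoms: none
Why: Jones oxidation of the lactol should give the keto‑lactone, whose C6 methylene (α to the ketone and to the ring oxygen) enolises under amine catalysis to the aromatic 2‑pyrone.

Step 3
Reactants: 5 but‑2‑yn‑1‑ol; 6 (3,4‑dimethoxyphenyl)magnesium bromide
Product: 7 (2E)‑2‑(3,4‑dimethoxyphenyl)but‑2‑en‑1‑ol
Conditions: 6 (2.5 equiv), CuI (10 mol %), THF–PhMe, 60 °C; then aq NH4Cl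
Reagents that add atoms: none
Why: alkoxide‑directed anti‑carbomagnesiation of a propargylic alcohol places the aryl group on C2 through a five‑membered magnesacycle, so protonation should give the (E)‑alkene with aryl and methyl cis.

Step 4
Reactants: 4 5‑hydroxy‑2H‑pyran‑2‑one; 7 (2E)‑2‑(3,4‑dimethoxyphenyl)but‑2‑en‑1‑ol
Product: 8 5‑{[(2E)‑2‑(3,4‑dimethoxyphenyl)but‑2‑en‑1‑yl]oxy}‑2H‑pyran‑2‑one
Conditions: PPh3, DIAD, THF, 0 °C → 25 °C
Reagents that add atoms: none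
Why: Mitsunobu etherification; the phenol‑like enol OH of the hydroxypyrone should be alkylated by SN2 at the primary allylic carbon, keeping the alkene geometry.

Step 5
Reactants: 9 (1S)‑1‑[2,4,6‑tri(propan‑2‑yl)phenyl]ethanol
Product: 10 2‑[(1S)‑1‑(ethenyloxy)ethyl]‑1,3,5‑tri(propan‑2‑yl)benzene
Conditions: ethyl vinyl ether (solvent), Hg(OAc)2 (cat.), reflux
Reagents that add atoms: ethyl vinyl ether, C=COCC
Why: mercury‑catalysed transfer vinylation (transetherification) of a secondary alcohol; the carbinol stereocentre is not touched.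

Step 6
Reactants: 8 5‑{[(2E)‑2‑(3,4‑dimethoxyphenyl)but‑2‑en‑1‑yl]oxy}‑2H‑pyran‑2‑one; 10 2‑[(1S)‑1‑(ethenyloxy)ethyl]‑1,3,5‑tri(propan‑2‑yl)benzene
Product: 13 (4S,6R)‑6‑[(2R)‑3‑(3,4‑dimethoxyphenyl)but‑3‑en‑2‑yl]‑4‑{(1S)‑1‑[2,4,6‑tri(propan‑2‑yl)phenyl]ethoxy}cyclohex‑2‑en‑1‑one, via bridged lactone 11 (not isolated), via alkoxy diene 12 (not isolated)
Conditions: 10 (3 equiv), CH2Cl2, 1.3 GPa, 25 °C; then PhMe, 2,6‑di‑tert‑butyl‑4‑methylpyridine, 140 °C, sealed tube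
Reagents that add atoms: none
Why: The pyrone (C3=C4–C5=C6 as an electron‑poor diene) and the enol ether undergo an inverse‑demand Diels–Alder reaction that joins the enol‑ether CH2 to C6 and the alkoxy carbon to C3 of the pyrone (the regiochemistry of 2‑pyrones with vinyl ethers) to give bridged lactone 11; on heating, 11 loses CO2 by retro‑[4+2] to alkoxy diene 12, whose allyl dienyl ether unit undergoes a Claisen [3,3] shift to enone 13. The closest known reaction types are the pyrone/vinyl ether cycloaddition–decarboxylation used for benzannulation and the Claisen rearrangement of allyl dienol ethers; here the second intercepts the diene before it can lose alcohol and aromatise. The carbocycle is closed by the suprafacial [4+2] addition across C3 and C6 of the pyrone (both ring bonds in one concerted step), and the later events close no ring. The ether‑bearing stereocentre is controlled by the (1S)‑1‑arylethyl group of 10: in the s‑trans enol ether the triisopropylphenyl ring covers one π‑face, so the pyrone bonds to the Re face of the O‑bearing carbon; endo and exo adducts give the same diene after CO2 loss, so only this face selection counts. The side‑chain methine stereocentre is controlled by that ether centre through the chair Claisen transition state: the allyl unit adds to the diene terminus anti to the bulky ring alkoxy group, with the (E)‑alkene placing its methyl group equatorial (the ring α′‑centre formed here is re‑set in step 7). The step needs CO2 loss to outrun a Claisen shift within 11, which the lower barrier of the retro‑[4+2] should secure, and the Claisen shift of 12 to outrun loss of the auxiliary alcohol, which acid‑free conditions should secure because that elimination is acid‑catalysed and the sigmatropic shift is not.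

Step 7
Reactants: 13 (4S,6R)‑6‑[(2R)‑3‑(3,4‑dimethoxyphenyl)but‑3‑en‑2‑yl]‑4‑{(1S)‑1‑[2,4,6‑tri(propan‑2‑yl)phenyl]ethoxy}cyclohex‑2‑en‑1‑one
Product: 14 (4S,6S)‑6‑[(2S)‑3‑(3,4‑dimethoxyphenyl)but‑3‑en‑2‑yl]‑6‑(prop‑2‑en‑1‑yl)‑4‑{(1S)‑1‑[2,4,6‑tri(propan‑2‑yl)phenyl]ethoxy}cyclohex‑2‑en‑1‑one
Conditions: LiN(iPr)2, THF, –78 °C; allyl bromide, DMPU, –78 → –30 °C
Reagents that add atoms: allyl bromide, C=CCBr
Why: kinetic α′‑deprotonation and C‑allylation of the cross‑conjugated lithium dienolate should place the allyl group trans to the C4 alkoxy group (1,3‑shielding) and anti to the arylvinyl branch of the side chain (A1,3 strain keeps the side‑chain C–H in the enolate plane), both effects pointing to the same face; any O‑allyl dienol ether would converge on 14 by Claisen shift.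

Step 8
Reactants: 14 (4S,6S)‑6‑[(2S)‑3‑(3,4‑dimethoxyphenyl)but‑3‑en‑2‑yl]‑6‑(prop‑2‑en‑1‑yl)‑4‑{(1S)‑1‑[2,4,6‑tri(propan‑2‑yl)phenyl]ethoxy}cyclohex‑2‑en‑1‑one
Product: 17 (4S,6S)‑6‑[(2R)‑1‑(3,4‑dimethoxyphenyl)‑1‑oxopropan‑2‑yl]‑6‑(prop‑2‑en‑1‑yl)‑4‑{(1S)‑1‑[2,4,6‑tri(propan‑2‑yl)phenyl]ethoxy}cyclohex‑2‑en‑1‑one, via aryl epoxide 15 (not isolated), via glycol 16 (not isolated)
Conditions: dimethyldioxirane (1.05 equiv), acetone, –40 °C; then H5IO6, THF–H2O, 0 °C
Reagents that add atoms: water, O; dimethyldioxirane, CC1(C)OO1 (it supplies the epoxide oxygen, which leaves as formaldehyde when water opens the epoxide at the benzylic carbon)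
Why: electrophilic epoxidation should be fastest at the electron‑rich, aryl‑conjugated 1,1‑disubstituted alkene (terminal allyl and enone C=C react far more slowly), and periodic acid should hydrolyse the benzylic epoxide and cleave the glycol (Malaprade) to the aryl ketone without base, so the adjacent methine is not epimerised.

Step 9
Reactants: 17 (4S,6S)‑6‑[(2R)‑1‑(3,4‑dimethoxyphenyl)‑1‑oxopropan‑2‑yl]‑6‑(prop‑2‑en‑1‑yl)‑4‑{(1S)‑1‑[2,4,6‑tri(propan‑2‑yl)phenyl]ethoxy}cyclohex‑2‑en‑1‑one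
Product: 18 (4S,6S)‑6‑[(2R)‑1‑(3,4‑dimethoxyphenyl)‑1‑oxopropan‑2‑yl]‑4‑hydroxy‑6‑(prop‑2‑en‑1‑yl)cyclohex‑2‑en‑1‑one
Conditions: CF3CO2H, CH2Cl2, H2O (2 equiv), 0 °C
Reagents that add atoms: none
Why: acidolysis of the cation‑stabilised 1‑arylethyl ether (SN1 at the auxiliary carbon) leaves the C4–O bond, and so the C4 configuration, intact.

Step 10
Reactants: 18 (4S,6S)‑6‑[(2R)‑1‑(3,4‑dimethoxyphenyl)‑1‑oxopropan‑2‑yl]‑4‑hydroxy‑6‑(prop‑2‑en‑1‑yl)cyclohex‑2‑en‑1‑one
Product: 19 (4S,6S)‑6‑[(2R)‑1‑(3,4‑dimethoxyphenyl)‑1‑oxopropan‑2‑yl]‑4‑methoxy‑6‑(prop‑2‑en‑1‑yl)cyclohex‑2‑en‑1‑one (CNP0199951.2)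
Conditions: MeI, Ag2O, MeCN, 25 °C
Reagents that add atoms: iodomethane, CI
Why: Purdie methylation under neutral conditions should spare the epimerisable centre α to the aryl ketone and avoid base‑induced isomerisation of the 4‑hydroxy enone.

**Compound list**

1 | furan‑2‑ylmethanol | OCc1ccco1 | starting material
2 | 6‑hydroxy‑2H‑pyran‑3(6H)‑one (racemic) | OC1OCC(=O)C=C1 | intermediate
3 | 2H‑pyran‑2,5(6H)‑dione | O=C1COC(=O)C=C1 | intermediate (not isolated)
4 | 5‑hydroxy‑2H‑pyran‑2‑one | O=c1ccc(O)co1 | intermediate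
5 | but‑2‑yn‑1‑ol | CC#CCO | starting material
6 | (3,4‑dimethoxyphenyl)magnesium bromide | COc1ccc([Mg]Br)cc1OC | starting material
7 | (2E)‑2‑(3,4‑dimethoxyphenyl)but‑2‑en‑1‑ol | C/C=C(/CO)c1ccc(OC)c(OC)c1 | intermediate
8 | 5‑{[(2E)‑2‑(3,4‑dimethoxyphenyl)but‑2‑en‑1‑yl]oxy}‑2H‑pyran‑2‑one | C/C=C(/COc1ccc(=O)oc1)c1ccc(OC)c(OC)c1 | intermediate
9 | (1S)‑1‑[2,4,6‑tri(propan‑2‑yl)phenyl]ethanol | C[C@H](O)c1c(C(C)C)cc(C(C)C)cc1C(C)C | starting material
10 | 2‑[(1S)‑1‑(ethenyloxy)ethyl]‑1,3,5‑tri(propan‑2‑yl)benzene | C=CO[C@@H](C)c1c(C(C)C)cc(C(C)C)cc1C(C)C | intermediate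
11 | (1S,4S,5S)‑7‑{[(2E)‑2‑(3,4‑dimethoxyphenyl)but‑2‑en‑1‑yl]oxy}‑5‑{(1S)‑1‑[2,4,6‑tri(propan‑2‑yl)phenyl]ethoxy}‑2‑oxabicyclo[2.2.2]oct‑7‑en‑3‑one (endo adduct shown; the exo adduct gives the same 12) | O=C1O[C@H]2C[C@H](O[C@@H](C)c3c(C(C)C)cc(C(C)C)cc3C(C)C)[C@@H]1C=C2OC/C(=C/C)c1ccc(OC)c(OC)c1 | intermediate (not isolated)
12 | (5S)‑2‑{[(2E)‑2‑(3,4‑dimethoxyphenyl)but‑2‑en‑1‑yl]oxy}‑5‑{(1S)‑1‑[2,4,6‑tri(propan‑2‑yl)phenyl]ethoxy}cyclohexa‑1,3‑diene | C/C=C(/COC1=CC[C@H](O[C@@H](C)c2c(C(C)C)cc(C(C)C)cc2C(C)C)C=C1)c1ccc(OC)c(OC)c1 | intermediate (not isolated)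
13 | (4S,6R)‑6‑[(2R)‑3‑(3,4‑dimethoxyphenyl)but‑3‑en‑2‑yl]‑4‑{(1S)‑1‑[2,4,6‑tri(propan‑2‑yl)phenyl]ethoxy}cyclohex‑2‑en‑1‑one | C=C(c1ccc(OC)c(OC)c1)[C@H](C)[C@H]1C[C@H](O[C@@H](C)c2c(C(C)C)cc(C(C)C)cc2C(C)C)C=CC1=O | intermediate
14 | (4S,6S)‑6‑[(2S)‑3‑(3,4‑dimethoxyphenyl)but‑3‑en‑2‑yl]‑6‑(prop‑2‑en‑1‑yl)‑4‑{(1S)‑1‑[2,4,6‑tri(propan‑2‑yl)phenyl]ethoxy}cyclohex‑2‑en‑1‑one | C=CC[C@@]1([C@@H](C)C(=C)c2ccc(OC)c(OC)c2)C[C@H](O[C@@H](C)c3c(C(C)C)cc(C(C)C)cc3C(C)C)C=CC1=O | intermediate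
15 | 2‑aryloxiran‑2‑yl analogue of 14 (both epimers at the oxirane carbon) | C=CC[C@@]1([C@@H](C)C2(CO2)c2ccc(OC)c(OC)c2)C[C@H](O[C@@H](C)c3c(C(C)C)cc(C(C)C)cc3C(C)C)C=CC1=O | intermediate (not isolated)
16 | 1‑aryl‑1,2‑dihydroxyethyl analogue of 14 (both epimers at the carbinol carbon) | C=CC[C@@]1([C@@H](C)C(O)(CO)c2ccc(OC)c(OC)c2)C[C@H](O[C@@H](C)c3c(C(C)C)cc(C(C)C)cc3C(C)C)C=CC1=O | intermediate (not isolated)
17 | (4S,6S)‑6‑[(2R)‑1‑(3,4‑dimethoxyphenyl)‑1‑oxopropan‑2‑yl]‑6‑(prop‑2‑en‑1‑yl)‑4‑{(1S)‑1‑[2,4,6‑tri(propan‑2‑yl)phenyl]ethoxy}cyclohex‑2‑en‑1‑one | C=CC[C@@]1([C@@H](C)C(=O)c2ccc(OC)c(OC)c2)C[C@H](O[C@@H](C)c3c(C(C)C)cc(C(C)C)cc3C(C)C)C=CC1=O | intermediate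
18 | (4S,6S)‑6‑[(2R)‑1‑(3,4‑dimethoxyphenyl)‑1‑oxopropan‑2‑yl]‑4‑hydroxy‑6‑(prop‑2‑en‑1‑yl)cyclohex‑2‑en‑1‑one | C=CC[C@@]1([C@@H](C)C(=O)c2ccc(OC)c(OC)c2)C[C@H](O)C=CC1=O | intermediate
19 | (4S,6S)‑6‑[(2R)‑1‑(3,4‑dimethoxyphenyl)‑1‑oxopropan‑2‑yl]‑4‑methoxy‑6‑(prop‑2‑en‑1‑yl)cyclohex‑2‑en‑1‑one | C=CC[C@@]1([C@@H](C)C(=O)c2ccc(OC)c(OC)c2)C[C@H](OC)C=CC1=O | target

**Step count and risks**

Total step count: 10. Longest linear sequence: 8 steps (1, 2, 4, 6, 7, 8, 9, 10, from furfuryl alcohol).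

Step 6 (most at risk). The donor‑substituted pyrone may add the hindered enol ether too slowly, and diene 12 may lose the auxiliary alcohol (aromatisation) before the sigmatropic shift. The fallback adds a temporary bromine activator at C3 of the pyrone; it sets out from 7 and 10 and comes back at 13. Commercial (4‑bromofuran‑2‑yl)methanol would be taken through the conditions of steps 1 and 2 to 5‑bromo‑6‑hydroxy‑2H‑pyran‑3(6H)‑one F1, then 3‑bromo‑2H‑pyran‑2,5(6H)‑dione F2 (not isolated) and 3‑bromo‑5‑hydroxy‑2H‑pyran‑2‑one F3. Mitsunobu coupling with 7 would give the bromopyrone ether F4. 3‑Bromo‑2‑pyrones are the standard ambiphilic partners of vinyl ethers and should add 10 at 25–80 °C without pressure to the bridged bromolactone F5. On heating, F5 should lose CO2 to the bromodiene F6, which should rearrange to the 3‑bromo enone F7. Hydrodehalogenation of this β‑bromo enone with Bu3SnH and Pd(PPh3)4 would give 13.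

Step 8. Oxidation may stray to the terminal allyl group, or the aryl epoxide may rearrange to an aldehyde instead of being hydrolysed. The fallback moves the oxidation ahead of the allylation, so that the only other alkene is the electron‑poor enone; it sets out from 13 and comes back at 17. Dihydroxylation of 13 with OsO4 (cat.) and N‑methylmorpholine N‑oxide would give the glycol F8. 2,2‑Dimethoxypropane with pyridinium tosylate would give the acetonide F9, and allylation as in step 7 would give the allylated acetonide F10. H5IO6 in wet THF would then hydrolyse the acetonide and cleave the glycol to 17.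

Step 7. The hindered enolate may react on oxygen, may equilibrate to the extended dienolate by proton transfer, or may show incomplete facial control. The fallback is a Tsuji decarboxylative allylation; it sets out from 13 and comes back at 14. The kinetic enolate of 13 would be trapped on oxygen with allyl chloroformate to the allyl dienyl carbonate F11. Pd(PPh3)4 (zerovalent palladium) would ionise the allyl carbonate, CO2 would be lost, and the palladium enolate/π‑allyl pair would recombine at C6 to give 14. A chiral phosphinooxazoline ligand could reinforce the facial preference of the substrate.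

**Further compounds**

F1 | step 6 | 5‑bromo‑6‑hydroxy‑2H‑pyran‑3(6H)‑one | OC1OCC(=O)C=C1Br
F2 | step 6 | 3‑bromo‑2H‑pyran‑2,5(6H)‑dione | O=C1COC(=O)C(Br)=C1
F3 | step 6 | 3‑bromo‑5‑hydroxy‑2H‑pyran‑2‑one | O=c1occ(O)cc1Br
F4 | step 6 | 3‑bromo‑5‑{[(2E)‑2‑(3,4‑dimethoxyphenyl)but‑2‑en‑1‑yl]oxy}‑2H‑pyran‑2‑one | C/C=C(/COc1coc(=O)c(Br)c1)c1ccc(OC)c(OC)c1
F5 | step 6 | 4‑bromo analogue of bridged lactone 11 | O=C1O[C@H]2C[C@H](O[C@@H](C)c3c(C(C)C)cc(C(C)C)cc3C(C)C)[C@]1(Br)C=C2OC/C(=C/C)c1ccc(OC)c(OC)c1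
F6 | step 6 | 4‑bromo analogue of diene 12 | C/C=C(/COC1=CC[C@H](O[C@@H](C)c2c(C(C)C)cc(C(C)C)cc2C(C)C)C(Br)=C1)c1ccc(OC)c(OC)c1
F7 | step 6 | 3‑bromo analogue of enone 13 | C=C(c1ccc(OC)c(OC)c1)[C@H](C)[C@H]1C[C@H](O[C@@H](C)c2c(C(C)C)cc(C(C)C)cc2C(C)C)C(Br)=CC1=O
F8 | step 8 | glycol from 13 (both epimers at the new carbinol carbon) | OCC(O)(c1ccc(OC)c(OC)c1)[C@H](C)[C@H]1C[C@H](O[C@@H](C)c2c(C(C)C)cc(C(C)C)cc2C(C)C)C=CC1=O
F9 | step 8 | acetonide of F8 | CC1(C)OCC(O1)(c1ccc(OC)c(OC)c1)[C@H](C)[C@H]1C[C@H](O[C@@H](C)c2c(C(C)C)cc(C(C)C)cc2C(C)C)C=CC1=O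
F10 | step 8 | C6‑allylated acetonide | C=CC[C@@]1([C@@H](C)C2(COC(C)(C)O2)c2ccc(OC)c(OC)c2)C[C@H](O[C@@H](C)c3c(C(C)C)cc(C(C)C)cc3C(C)C)C=CC1=O
F11 | step 7 | allyl dienyl carbonate of 13 | C=CCOC(=O)OC1=C([C@@H](C)C(=C)c2ccc(OC)c(OC)c2)C[C@H](O[C@@H](C)c3c(C(C)C)cc(C(C)C)cc3C(C)C)C=C1
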